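**Plan**

- Retrosynthesis (germacrane numbering: C-1=C-10 alkene, C-4/C-5 epoxide, C-6 and C-8 acyloxy carbons, C-7 isopropyl): the C-8 tiglate and then the C-6 (2R,3S)-3-hydroxy-2-methylbutanoate are cut, the isopropyl is taken back to isopropenyl, and the ten-membered ring is opened at C-6–C-7.
- The feature that allows this is the homoallylic alcohol unit O–C-6–C-7–C-11(=C-12) in the cyclodecene ring: it is the retron of a γ-selective addition of a 2-methylallyl metal terminus (C-12–C-11=C-7) to an aldehyde at C-6, run intramolecularly on an acyclic (4R,5S)-epoxy aldehyde that already carries the C-8 oxygen.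
- The open chain is cut at C-1–C-2 (B-alkyl Suzuki–Miyaura coupling of an alkenyl iodide with a borane from a C6 diene) and at C-8–C-9 (propargylation of 3-methylbut-2-enal).
- Forward: C-8 carbinol, C-12 oxygen by allylic oxidation, C-1=C-10 alkene by carboalumination, chain union, allylic chloride and epoxy aldehyde, ring closure (the only ring formed after the epoxide), hydrogenation, two esterifications.
- Stereochemistry: C-8 from catalyst-controlled propargylation; C-4/C-5 from Sharpless epoxidation with D-(−)-diethyl tartrate; C-6 and C-7 from the ring closure under control of C-8 and the epoxide; the side-chain diad from an Evans syn aldol.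

Key step: step 14

Remark: ring compounds are named with germacrane numbering, and the Why lines use the same atom numbers for the open-chain precursors; descriptors at C-5 and C-7 change in some intermediates by priority only.
Assumption: the (R)-configured phosphoric acid in step 1 is taken to give the (R)-carbinol, as with aryl and alkenyl aldehydes; the antipodal catalyst serves if the sense is opposite.

Step 1
Reactants: 1 3-methylbut-2-enal; 2 4,4,5,5-tetramethyl-2-(propa-1,2-dien-1-yl)-1,3,2-dioxaborolane (allenylboronic acid pinacol ester)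
Product: 3 (R)-6-methylhept-5-en-1-yn-4-ol
Conditions: (R)-TRIP phosphoric acid (5 mol %), 4 Å MS, toluene, 0 °C; aqueous work-up
Reagents that add atoms: none
Why: Chiral Brønsted acid-catalysed propargylation, in which the allenylboronate adds by SE2′ through a six-membered chair organised by the phosphoric acid, so the catalyst sets the C-8 carbinol as R and only 1,2-addition to the enal occurs.

Step 2
Reactants: 3 (R)-6-methylhept-5-en-1-yn-4-ol
Product: 4 1-methoxy-4-({[(4R)-6-methylhept-5-en-1-yn-4-yl]oxy}methyl)benzene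
Conditions: NaH (1.05 equiv), 4-methoxybenzyl chloride, Bu4NI (cat.), THF/DMF, 0 °C → rt
Reagents that add atoms: 4-methoxybenzyl chloride, COc1ccc(CCl)cc1
Why: Williamson etherification of the sodium alkoxide, which does not touch the carbinol stereocentre and gives a C-8 ether that is removed late under neutral oxidative conditions.

Step 3
Reactants: 4 1-methoxy-4-({[(4R)-6-methylhept-5-en-1-yn-4-yl]oxy}methyl)benzene
Product: 5 (2E,4R)-4-[(4-methoxybenzyl)oxy]-2-methylhept-2-en-6-yn-1-ol
Conditions: SeO2 (0.3 equiv), t-BuOOH (2.5 equiv), salicylic acid (cat.), CH2Cl2, 0 °C → rt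
Reagents that add atoms: tert-butyl hydroperoxide, CC(C)(C)OO (terminal oxidant; the oxygen is passed on by catalytic selenium dioxide, O=[Se]=O)
Why: Riley allylic oxidation (ene reaction at the less substituted alkene carbon, then [2,3]-sigmatropic shift) hydroxylates the (E)-methyl of the trisubstituted alkene, which fixes the E geometry of C-7=C-11 with C-12 oxygenated.

Step 4
Reactants: 5 (2E,4R)-4-[(4-methoxybenzyl)oxy]-2-methylhept-2-en-6-yn-1-ol
Product: 6 tert-butyl({(2E,4R)-4-[(4-methoxybenzyl)oxy]-2-methylhept-2-en-6-yn-1-yl}oxy)dimethylsilane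
Conditions: TBSCl, imidazole, DMF, 0 °C → rt
Reagents that add atoms: tert-butyldimethylsilyl chloride, CC(C)(C)[Si](C)(C)Cl
Why: Standard silylation of the primary allylic alcohol gives a C-12 ether that survives organoaluminium, palladium and base and is later removed by fluoride beside the benzylic ether.

Step 5
Reactants: 6 tert-butyl({(2E,4R)-4-[(4-methoxybenzyl)oxy]-2-methylhept-2-en-6-yn-1-yl}oxy)dimethylsilane
Product: 8 tert-butyl({(2E,4R,6E)-7-iodo-4-[(4-methoxybenzyl)oxy]-2,6-dimethylhepta-2,6-dien-1-yl}oxy)dimethylsilane, via alkenyldimethylalane 7 (not isolated)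
Conditions: Me3Al (3 equiv), Cp2ZrCl2 (0.25 equiv), CH2Cl2, −20 °C → rt; then I2, THF, −30 → 0 °C
Reagents that add atoms: trimethylaluminium, C[Al](C)C; iodine, II
Why: Zirconium-catalysed carboalumination (Negishi) adds methyl and aluminium syn across the terminal alkyne with the metal on the terminal carbon, and iodinolysis with retention gives the (E)-alkenyl iodide that becomes the C-1=C-10 alkene.

Step 6
Reactants: 9 (2E)-3-methylpent-2-en-4-yn-1-ol
Product: 10 (2E)-3-methylpenta-2,4-dien-1-ol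
Conditions: H2 (1 atm), Pd/CaCO3 poisoned with Pb(OAc)2 (Lindlar type), quinoline, EtOAc, rt, stopped after one equivalent
Reagents that add atoms: none
Why: Semihydrogenation of the terminal alkyne on poisoned palladium stops at the vinyl group and leaves the (E)-trisubstituted alkene (later C-4=C-5) unchanged.

Step 7
Reactants: 10 (2E)-3-methylpenta-2,4-dien-1-ol
Product: 11 (2E)-3-methylpenta-2,4-dien-1-yl pivalate
Conditions: PivCl, pyridine, DMAP (cat.), CH2Cl2, 0 °C → rt
Reagents that add atoms: pivaloyl chloride, CC(C)(C)C(Cl)=O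
Why: Acylation of the primary allylic alcohol gives a hindered ester that tolerates 9-BBN and the basic coupling and is later removed reductively beside the allylic chloride.

Step 8
Reactants: 11 (2E)-3-methylpenta-2,4-dien-1-yl pivalate; 8 tert-butyl({(2E,4R,6E)-7-iodo-4-[(4-methoxybenzyl)oxy]-2,6-dimethylhepta-2,6-dien-1-yl}oxy)dimethylsilane
Product: 13 (2E,6E,9R,10E)-12-[(tert-butyldimethylsilyl)oxy]-9-[(4-methoxybenzyl)oxy]-3,7,11-trimethyldodeca-2,6,10-trien-1-yl pivalate, via B-alkyl-9-borabicyclononane 12 (not isolated)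
Conditions: 11, 9-BBN-H dimer, THF, 0 °C → rt; then 8, Pd(dppf)Cl2 (5 mol %), AsPh3, Cs2CO3, DMF/THF/H2O, rt
Reagents that add atoms: none
Why: 9-BBN hydroborates only the terminal vinyl group of the diene at its CH2 end, and the B-alkyl Suzuki–Miyaura coupling of the primary borane with the alkenyl iodide forms the C-1–C-2 bond with retention of alkene geometry.

Step 9
Reactants: 13 (2E,6E,9R,10E)-12-[(tert-butyldimethylsilyl)oxy]-9-[(4-methoxybenzyl)oxy]-3,7,11-trimethyldodeca-2,6,10-trien-1-yl pivalate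
Product: 14 (2E,6E,9R,10E)-12-hydroxy-9-[(4-methoxybenzyl)oxy]-3,7,11-trimethyldodeca-2,6,10-trien-1-yl pivalate
Conditions: Bu4NF, THF, 0 °C
Reagents that add atoms: none
Why: Fluoride cleaves the primary silyl ether chemoselectively, the pivalate and the benzylic ether being inert.

Step 10
Reactants: 14 (2E,6E,9R,10E)-12-hydroxy-9-[(4-methoxybenzyl)oxy]-3,7,11-trimethyldodeca-2,6,10-trien-1-yl pivalate
Product: 16 (2E,6E,9R,10E)-12-chloro-9-[(4-methoxybenzyl)oxy]-3,7,11-trimethyldodeca-2,6,10-trien-1-yl pivalate, via allylic mesylate 15 (not isolated)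
Conditions: MsCl, 2,4,6-collidine, LiCl, DMF, 0 °C
Reagents that add atoms: lithium chloride, [Li+].[Cl-]
Why: The primary allylic mesylate formed in situ is displaced by chloride in an SN2 reaction, without allylic transposition or loss of alkene geometry.

Step 11
Reactants: 16 (2E,6E,9R,10E)-12-chloro-9-[(4-methoxybenzyl)oxy]-3,7,11-trimethyldodeca-2,6,10-trien-1-yl pivalate
Product: 17 (2E,6E,9R,10E)-12-chloro-9-[(4-methoxybenzyl)oxy]-3,7,11-trimethyldodeca-2,6,10-trien-1-ol
Conditions: iBu2AlH (2.5 equiv), CH2Cl2, −78 °C; Rochelle salt work-up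
Reagents that add atoms: none
Why: Reductive cleavage of the pivalate at low temperature frees the C-6 allylic alcohol while the allylic chloride and the benzylic ether are not reduced.

Step 12
Reactants: 17 (2E,6E,9R,10E)-12-chloro-9-[(4-methoxybenzyl)oxy]-3,7,11-trimethyldodeca-2,6,10-trien-1-ol
Product: 18 [(2R,3R)-3-{(3E,6R,7E)-9-chloro-6-[(4-methoxybenzyl)oxy]-4,8-dimethylnona-3,7-dien-1-yl}-3-methyloxiran-2-yl]methanol
Conditions: Ti(OiPr)4 (10 mol %), D-(−)-diethyl tartrate (12 mol %), t-BuOOH (decane solution), 4 Å MS, CH2Cl2, −20 °C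
Reagents that add atoms: tert-butyl hydroperoxide, CC(C)(C)OO
Why: Sharpless asymmetric epoxidation, in which the titanium tartrate binds the allylic alcohol and delivers oxygen only to the C-4=C-5 alkene on the face dictated by the D-tartrate, sets the (4R,5R) trans epoxide under reagent control.

Step 13
Reactants: 18 [(2R,3R)-3-{(3E,6R,7E)-9-chloro-6-[(4-methoxybenzyl)oxy]-4,8-dimethylnona-3,7-dien-1-yl}-3-methyloxiran-2-yl]methanol
Product: 19 (2S,3R)-3-{(3E,6R,7E)-9-chloro-6-[(4-methoxybenzyl)oxy]-4,8-dimethylnona-3,7-dien-1-yl}-3-methyloxirane-2-carbaldehyde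
Conditions: Dess–Martin periodinane, NaHCO3, CH2Cl2, 0 °C → rt
Reagents that add atoms: none
Why: Buffered hypervalent-iodine oxidation gives the α,β-epoxy aldehyde without epimerisation (the descriptor at C-5 changes by priority only) and leaves chloride, alkenes and the benzylic ether alone.

Step 14
Reactants: 19 (2S,3R)-3-{(3E,6R,7E)-9-chloro-6-[(4-methoxybenzyl)oxy]-4,8-dimethylnona-3,7-dien-1-yl}-3-methyloxirane-2-carbaldehyde
Product: 21 (4R,5R,6S,7R,8R)-4,5-epoxy-8-[(4-methoxybenzyl)oxy]germacra-1(10)E,11-dien-6-ol, via allyl(ethyl)zinc 20 (not isolated)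
Conditions: PdCl2(PPh3)2 (10 mol %), Et2Zn (hexane solution, 4 equiv), K2CO3, DMA, syringe-pump addition of 19 to a final 0.005 M, rt; NH4Cl work-up
Reagents that add atoms: none
Why: Zerovalent palladium (formed from PdCl2(PPh3)2 and Et2Zn) ionises the primary allylic chloride to a π-allylpalladium complex, Et2Zn transmetalates it to the nucleophilic, E/Z-equilibrating allyl(ethyl)zinc 20, and this adds through its γ-carbon (C-7) to the tethered formyl carbon (C-6) in a six-membered chair (Zimmerman–Traxler) array to give the zinc alkoxide of 21. The closest known reaction type is the palladium-catalysed, diethylzinc-mediated umpolung carbonyl allylation with allylic halides and esters, which has precedent for closing ten-membered rings from ω-(allylic chloride) 2,3-epoxy aldehydes of the farnesane series. The ten-membered carbocycle closes by intramolecular SE2′ carbonyl addition (10-exo-trig at the formyl group, through the internal terminus of the allyl unit), so the C-11=C-12 alkene ends exocyclic as the isopropenyl group. C-7 is controlled by the resident C-8 stereocentre: with H-8 eclipsing the allyl plane (minimal 1,3-allylic strain) the aldehyde enters anti to the C-8–O bond, which gives the 7,8-trans relation. C-6 is controlled by the epoxide and the ring: the C-5–O bond lies anti to the forming bond with H-5 inside, and strain in the ten-membered transition state is expected to favour the chair with the epoxide carbon equatorial and the C-8 branch axial (reaction through the (Z)-σ-allylzinc), which gives the 6,7-cis carbinol. The step needs γ- over α-attack (secured by the closed six-membered transition state, α-attack requiring a twelve-membered ring), cyclisation over oligomerisation (slow addition at high dilution) and survival of epoxide and δ-alkoxy group (neutral, weakly Lewis-acidic allylzinc at room temperature, an ether being too poor a leaving group for 1,4-elimination).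

Step 15
Reactants: 21 (4R,5R,6S,7R,8R)-4,5-epoxy-8-[(4-methoxybenzyl)oxy]germacra-1(10)E,11-dien-6-ol
Product: 22 (4R,5R,6S,7R,8R)-4,5-epoxy-8-[(4-methoxybenzyl)oxy]germacr-1(10)E-en-6-ol
Conditions: H2 (1 atm), RhCl(PPh3)3 (10 mol %), toluene/EtOH, rt
Reagents that add atoms: none
Why: Homogeneous hydrogenation with the bulky rhodium phosphine catalyst saturates the 1,1-disubstituted isopropenyl alkene much faster than the trisubstituted ring alkene and does not open the epoxide or cleave the benzylic ether; no stereocentre is formed.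

Step 16
Reactants: 23 (R)-4-benzyl-3-propionyloxazolidin-2-one; 24 acetaldehyde
Product: 26 (R)-4-benzyl-3-[(2R,3S)-3-hydroxy-2-methylbutanoyl]oxazolidin-2-one, via Z-boron enolate 25 (not isolated)
Conditions: Bu2BOTf, iPr2NEt, CH2Cl2, −78 → 0 °C; then 24, −78 → 0 °C; pH 7 buffer, H2O2, MeOH
Reagents that add atoms: none
Why: Evans syn aldol, in which the (Z)-dibutylboron enolate reacts through a chair transition state with the auxiliary benzyl group shielding one enolate face, sets the 2R,3S syn diad.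

Step 17
Reactants: 26 (R)-4-benzyl-3-[(2R,3S)-3-hydroxy-2-methylbutanoyl]oxazolidin-2-one
Product: 27 (R)-4-benzyl-3-{(2R,3S)-2-methyl-3-[(triethylsilyl)oxy]butanoyl}oxazolidin-2-one
Conditions: TESOTf, 2,6-lutidine, CH2Cl2, −78 → 0 °C
Reagents that add atoms: triethylsilyl triflate, CC[Si](CC)(CC)OS(=O)(=O)C(F)(F)F
Why: Silylation under weakly basic conditions protects the β-hydroxyl without retro-aldol or epimerisation, as an ether that can be removed at the end under very mild conditions.

Step 18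
Reactants: 27 (R)-4-benzyl-3-{(2R,3S)-2-methyl-3-[(triethylsilyl)oxy]butanoyl}oxazolidin-2-one
Product: 29 (2R,3S)-2-methyl-3-[(triethylsilyl)oxy]butanoic acid, via peroxy acid 28 (not isolated)
Conditions: LiOH, H2O2, THF/H2O, 0 °C; then Na2SO3; KHSO4 to pH 4–5 at 0 °C
Reagents that add atoms: hydrogen peroxide, OO (as lithium hydroperoxide formed with lithium hydroxide, [Li+].[OH-])
Why: Lithium hydroperoxide attacks the exocyclic imide carbonyl selectively and sulfite reduces the peroxy acid, which gives the acid without epimerisation of the α-centre and returns the auxiliary.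

Step 19
Reactants: 22 (4R,5R,6S,7R,8R)-4,5-epoxy-8-[(4-methoxybenzyl)oxy]germacr-1(10)E-en-6-ol; 29 (2R,3S)-2-methyl-3-[(triethylsilyl)oxy]butanoic acid
Product: 31 (4R,5R,6S,7S,8R)-4,5-epoxy-8-[(4-methoxybenzyl)oxy]germacr-1(10)E-en-6-yl (2R,3S)-2-methyl-3-[(triethylsilyl)oxy]butanoate, via silyloxybutanoic mixed anhydride 30 (not isolated)
Conditions: 29, 2,4,6-trichlorobenzoyl chloride, Et3N, toluene, rt; then 22, DMAP, toluene, rt → 40 °C
Reagents that add atoms: none
Why: Yamaguchi esterification, in which DMAP opens the mixed anhydride at the less hindered carbonyl and the acylpyridinium acylates the hindered C-6 hydroxyl with retention at C-6 and without ketene formation at the α-stereocentre.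

Step 20
Reactants: 31 (4R,5R,6S,7S,8R)-4,5-epoxy-8-[(4-methoxybenzyl)oxy]germacr-1(10)E-en-6-yl (2R,3S)-2-methyl-3-[(triethylsilyl)oxy]butanoate
Product: 32 (4R,5R,6S,7S,8R)-4,5-epoxy-8-hydroxygermacr-1(10)E-en-6-yl (2R,3S)-2-methyl-3-[(triethylsilyl)oxy]butanoate
Conditions: DDQ, CH2Cl2/pH 7 phosphate buffer (10:1), 0 °C
Reagents that add atoms: none
Why: Oxidation of the electron-rich benzyl ether to an oxocarbenium ion and its hydrolysis frees the C-8 hydroxyl under buffered conditions that spare epoxide, ring alkene, ester and silyl ether.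

Step 21
Reactants: 32 (4R,5R,6S,7S,8R)-4,5-epoxy-8-hydroxygermacr-1(10)E-en-6-yl (2R,3S)-2-methyl-3-[(triethylsilyl)oxy]butanoate; 33 (2E)-2-methylbut-2-enoic acid (tiglic acid)
Product: 35 (4R,5R,6S,7S,8R)-4,5-epoxy-6-({(2R,3S)-2-methyl-3-[(triethylsilyl)oxy]butanoyl}oxy)germacr-1(10)E-en-8-yl (2E)-2-methylbut-2-enoate, via tiglic mixed anhydride 34 (not isolated)
Conditions: 33, 2,4,6-trichlorobenzoyl chloride, Et3N, toluene, rt; then 32, DMAP, toluene, 60 °C
Reagents that add atoms: none
Why: Yamaguchi esterification of the secondary C-8 hydroxyl, the only free hydroxyl, with the thermodynamically stable (E)-acid, so no geometric isomerisation of the enoate is expected.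

Step 22
Reactants: 35 (4R,5R,6S,7S,8R)-4,5-epoxy-6-({(2R,3S)-2-methyl-3-[(triethylsilyl)oxy]butanoyl}oxy)germacr-1(10)E-en-8-yl (2E)-2-methylbut-2-enoate
Product: 36 (4R,5R,6S,7S,8R)-4,5-epoxy-6-{[(2R,3S)-3-hydroxy-2-methylbutanoyl]oxy}germacr-1(10)E-en-8-yl (2E)-2-methylbut-2-enoate (CNP0159364.1)
Conditions: HF·pyridine, pyridine, THF, 0 °C
Reagents that add atoms: none
Why: Pyridine-buffered fluoride cleaves the secondary triethylsilyl ether quickly, under conditions mild enough to avoid transannular opening of the epoxide, acyl migration and β-elimination of the hydroxy ester.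

**Compound list**

1 | 3-methylbut-2-enal | CC(C)=CC=O | starting material
2 | 4,4,5,5-tetramethyl-2-(propa-1,2-dien-1-yl)-1,3,2-dioxaborolane | C=C=CB1OC(C)(C)C(C)(C)O1 | starting material
3 | (R)-6-methylhept-5-en-1-yn-4-ol | C#CC[C@@H](O)C=C(C)C | intermediate
4 | 1-methoxy-4-({[(4R)-6-methylhept-5-en-1-yn-4-yl]oxy}methyl)benzene | C#CC[C@@H](OCc1ccc(OC)cc1)C=C(C)C | intermediate
5 | (2E,4R)-4-[(4-methoxybenzyl)oxy]-2-methylhept-2-en-6-yn-1-ol | C#CC[C@@H](OCc1ccc(OC)cc1)/C=C(\C)CO | intermediate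
6 | tert-butyl({(2E,4R)-4-[(4-methoxybenzyl)oxy]-2-methylhept-2-en-6-yn-1-yl}oxy)dimethylsilane | C#CC[C@@H](OCc1ccc(OC)cc1)/C=C(\C)CO[Si](C)(C)C(C)(C)C | intermediate
7 | {(1E,4R,5E)-7-[(tert-butyldimethylsilyl)oxy]-4-[(4-methoxybenzyl)oxy]-2,6-dimethylhepta-1,5-dien-1-yl}dimethylalane | C[Al](C)/C=C(\C)C[C@@H](OCc1ccc(OC)cc1)/C=C(\C)CO[Si](C)(C)C(C)(C)C | intermediate
8 | tert-butyl({(2E,4R,6E)-7-iodo-4-[(4-methoxybenzyl)oxy]-2,6-dimethylhepta-2,6-dien-1-yl}oxy)dimethylsilane | I/C=C(\C)C[C@@H](OCc1ccc(OC)cc1)/C=C(\C)CO[Si](C)(C)C(C)(C)C | intermediate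
9 | (2E)-3-methylpent-2-en-4-yn-1-ol | C#C/C(C)=C/CO | starting material
10 | (2E)-3-methylpenta-2,4-dien-1-ol | C=C/C(C)=C/CO | intermediate
11 | (2E)-3-methylpenta-2,4-dien-1-yl pivalate | C=C/C(C)=C/COC(=O)C(C)(C)C | intermediate
12 | (2E)-5-(9-borabicyclo[3.3.1]nonan-9-yl)-3-methylpent-2-en-1-yl pivalate | CC(C)(C)C(=O)OC/C=C(\C)CCB1C2CCCC1CCC2 | intermediate
13 | (2E,6E,9R,10E)-12-[(tert-butyldimethylsilyl)oxy]-9-[(4-methoxybenzyl)oxy]-3,7,11-trimethyldodeca-2,6,10-trien-1-yl pivalate | CC(C)(C)C(=O)OC/C=C(\C)CC/C=C(\C)C[C@@H](OCc1ccc(OC)cc1)/C=C(\C)CO[Si](C)(C)C(C)(C)C | intermediate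
14 | (2E,6E,9R,10E)-12-hydroxy-9-[(4-methoxybenzyl)oxy]-3,7,11-trimethyldodeca-2,6,10-trien-1-yl pivalate | CC(C)(C)C(=O)OC/C=C(\C)CC/C=C(\C)C[C@@H](OCc1ccc(OC)cc1)/C=C(\C)CO | intermediate
15 | (2E,6E,9R,10E)-9-[(4-methoxybenzyl)oxy]-3,7,11-trimethyl-12-[(methylsulfonyl)oxy]dodeca-2,6,10-trien-1-yl pivalate | CC(C)(C)C(=O)OC/C=C(\C)CC/C=C(\C)C[C@@H](OCc1ccc(OC)cc1)/C=C(\C)COS(C)(=O)=O | intermediate
16 | (2E,6E,9R,10E)-12-chloro-9-[(4-methoxybenzyl)oxy]-3,7,11-trimethyldodeca-2,6,10-trien-1-yl pivalate | CC(C)(C)C(=O)OC/C=C(\C)CC/C=C(\C)C[C@@H](OCc1ccc(OC)cc1)/C=C(\C)CCl | intermediate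
17 | (2E,6E,9R,10E)-12-chloro-9-[(4-methoxybenzyl)oxy]-3,7,11-trimethyldodeca-2,6,10-trien-1-ol | OC/C=C(\C)CC/C=C(\C)C[C@@H](OCc1ccc(OC)cc1)/C=C(\C)CCl | intermediate
18 | [(2R,3R)-3-{(3E,6R,7E)-9-chloro-6-[(4-methoxybenzyl)oxy]-4,8-dimethylnona-3,7-dien-1-yl}-3-methyloxiran-2-yl]methanol | OC[C@H]1O[C@]1(C)CC/C=C(\C)C[C@@H](OCc1ccc(OC)cc1)/C=C(\C)CCl | intermediate
19 | (2S,3R)-3-{(3E,6R,7E)-9-chloro-6-[(4-methoxybenzyl)oxy]-4,8-dimethylnona-3,7-dien-1-yl}-3-methyloxirane-2-carbaldehyde | O=C[C@H]1O[C@]1(C)CC/C=C(\C)C[C@@H](OCc1ccc(OC)cc1)/C=C(\C)CCl | intermediate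
20 | allyl(ethyl)zinc from 19 (ZnEt in place of Cl at C-12; σ-allyl, E/Z-equilibrating at C-7=C-11) | O=C[C@H]1O[C@]1(C)CC/C=C(\C)C[C@@H](OCc1ccc(OC)cc1)C=C(C)C[Zn]CC | intermediate
21 | (4R,5R,6S,7R,8R)-4,5-epoxy-8-[(4-methoxybenzyl)oxy]germacra-1(10)E,11-dien-6-ol | COc1ccc(CO[C@@H]2C/C(C)=C/CC[C@@]3(C)O[C@@H]3[C@@H](O)[C@H]2C(C)=C)cc1 | intermediate
22 | (4R,5R,6S,7R,8R)-4,5-epoxy-8-[(4-methoxybenzyl)oxy]germacr-1(10)E-en-6-ol | COc1ccc(CO[C@@H]2C/C(C)=C/CC[C@@]3(C)O[C@@H]3[C@@H](O)[C@H]2C(C)C)cc1 | intermediate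
23 | (R)-4-benzyl-3-propionyloxazolidin-2-one | CCC(=O)N1[C@H](Cc2ccccc2)COC1=O | starting material
24 | acetaldehyde | CC=O | starting material
25 | (Z)-dibutylboron enolate of 23 | C/C=C(\OB(CCCC)CCCC)N1[C@H](Cc2ccccc2)COC1=O | intermediate
26 | (R)-4-benzyl-3-[(2R,3S)-3-hydroxy-2-methylbutanoyl]oxazolidin-2-one | C[C@H](O)[C@@H](C)C(=O)N1[C@H](Cc2ccccc2)COC1=O | intermediate
27 | (R)-4-benzyl-3-{(2R,3S)-2-methyl-3-[(triethylsilyl)oxy]butanoyl}oxazolidin-2-one | C[C@H](O[Si](CC)(CC)CC)[C@@H](C)C(=O)N1[C@H](Cc2ccccc2)COC1=O | intermediate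
28 | (2R,3S)-2-methyl-3-[(triethylsilyl)oxy]butaneperoxoic acid | C[C@H](O[Si](CC)(CC)CC)[C@@H](C)C(=O)OO | intermediate
29 | (2R,3S)-2-methyl-3-[(triethylsilyl)oxy]butanoic acid | C[C@H](O[Si](CC)(CC)CC)[C@@H](C)C(=O)O | intermediate
30 | (2R,3S)-2-methyl-3-[(triethylsilyl)oxy]butanoic 2,4,6-trichlorobenzoic anhydride | C[C@H](O[Si](CC)(CC)CC)[C@@H](C)C(=O)OC(=O)c1c(Cl)cc(Cl)cc1Cl | intermediate
31 | (4R,5R,6S,7S,8R)-4,5-epoxy-8-[(4-methoxybenzyl)oxy]germacr-1(10)E-en-6-yl (2R,3S)-2-methyl-3-[(triethylsilyl)oxy]butanoate | COc1ccc(CO[C@@H]2C/C(C)=C/CC[C@@]3(C)O[C@@H]3[C@@H](OC(=O)[C@H](C)[C@H](C)O[Si](CC)(CC)CC)[C@H]2C(C)C)cc1 | intermediate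
32 | (4R,5R,6S,7S,8R)-4,5-epoxy-8-hydroxygermacr-1(10)E-en-6-yl (2R,3S)-2-methyl-3-[(triethylsilyl)oxy]butanoate | O[C@@H]1C/C(C)=C/CC[C@@]2(C)O[C@@H]2[C@@H](OC(=O)[C@H](C)[C@H](C)O[Si](CC)(CC)CC)[C@H]1C(C)C | intermediate
33 | (2E)-2-methylbut-2-enoic acid (tiglic acid) | C/C=C(\C)C(=O)O | starting material
34 | (2E)-2-methylbut-2-enoic 2,4,6-trichlorobenzoic anhydride | C/C=C(\C)C(=O)OC(=O)c1c(Cl)cc(Cl)cc1Cl | intermediate
35 | (4R,5R,6S,7S,8R)-4,5-epoxy-6-({(2R,3S)-2-methyl-3-[(triethylsilyl)oxy]butanoyl}oxy)germacr-1(10)E-en-8-yl (2E)-2-methylbut-2-enoate | C/C=C(\C)C(=O)O[C@@H]1C/C(C)=C/CC[C@@]2(C)O[C@@H]2[C@@H](OC(=O)[C@H](C)[C@H](C)O[Si](CC)(CC)CC)[C@H]1C(C)C | intermediate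
36 | (4R,5R,6S,7S,8R)-4,5-epoxy-6-{[(2R,3S)-3-hydroxy-2-methylbutanoyl]oxy}germacr-1(10)E-en-8-yl (2E)-2-methylbut-2-enoate | C/C=C(\C)C(=O)O[C@@H]1C/C(C)=C/CC[C@@]2(C)O[C@@H]2[C@@H](OC(=O)[C@H](C)[C@H](C)O)[C@H]1C(C)C | target

**Count**

Total step count: 22. Longest linear sequence: 17 steps (steps 1–5, 8–15, 19–22).

**Steps most likely to fail**

Step 14 (ring closure). The risk is loss of facial control at the formyl carbon, through competition of the chair with the C-8 branch equatorial or of an open transition state; oligomerisation and 1,4-elimination of the δ-alkoxy allylzinc are further risks.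

Step 3 (allylic oxidation). The risk is a sluggish ene reaction at an alkene deactivated by the allylic ether, with over-oxidation to the enal and attack at the propargylic position. The fallback builds the oxidised E terminus by olefination. It sets out from 4: dihydroxylation of the only alkene (OsO4 cat., N-methylmorpholine N-oxide, acetone/H2O) would give (4R)-4-[(4-methoxybenzyl)oxy]-2-methylhept-6-yne-2,3-diol F1 as a mixture at C-3. NaIO4 cleavage would give (R)-2-[(4-methoxybenzyl)oxy]pent-4-ynal F2. Wittig reaction with ethyl 2-(triphenylphosphoranylidene)propanoate (CH2Cl2, rt) would give ethyl (2E,4R)-4-[(4-methoxybenzyl)oxy]-2-methylhept-2-en-6-ynoate F3, and iBu2AlH (CH2Cl2, −78 °C) reduces the ester; the sequence comes back to the route at 5.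

Step 1 (propargylation). The risk is insufficient enantiofacial discrimination with a small aliphatic β,β-disubstituted enal, which would carry a diastereomer through the whole route. The fallback sets C-8 by reagent-controlled ketone reduction. It sets out from 1: a Barbier reaction with propargyl bromide and Zn dust (THF/aq. NH4Cl) would give racemic 6-methylhept-5-en-1-yn-4-ol F4. Dess–Martin oxidation would give 6-methylhept-5-en-1-yn-4-one F5, used at once to avoid isomerisation to the allenyl ketone. Corey–Bakshi–Shibata reduction ((S)-2-methyl-CBS-oxazaborolidine, catecholborane, toluene, −78 °C, the alkenyl group acting as the large substituent) should give the (R)-alcohol; the sequence comes back to the route at 3.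

**Further compounds**

F1 | step 3 | (4R)-4-[(4-methoxybenzyl)oxy]-2-methylhept-6-yne-2,3-diol | C#CC[C@@H](OCc1ccc(OC)cc1)C(O)C(C)(C)O
F2 | step 3 | (R)-2-[(4-methoxybenzyl)oxy]pent-4-ynal | C#CC[C@@H](OCc1ccc(OC)cc1)C=O
F3 | step 3 | ethyl (2E,4R)-4-[(4-methoxybenzyl)oxy]-2-methylhept-2-en-6-ynoate | C#CC[C@@H](OCc1ccc(OC)cc1)/C=C(\C)C(=O)OCC
F4 | step 1 | racemic 6-methylhept-5-en-1-yn-4-ol | C#CCC(O)C=C(C)C
F5 | step 1 | 6-methylhept-5-en-1-yn-4-one | C#CCC(=O)C=C(C)C
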